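## Analysis of the target

Compound 37 is a 9,13-epoxylabdane. It has a trans-decalin (ring A: C1–C5, C10 with gem-dimethyl C4; ring B: C5–C10), a tetrahydrofuran (O, C9, C11, C12, C13) spiro-fused at C9, and a 2,3-dihydrofuran (C13, C14, C15, O, C16) spiro-fused at C13. There are six stereocentres, 5S,6R,8R,9R,10S,13R: H-5 is α and the C10 methyl β (trans fusion), the C8 methyl is α and equatorial, the C9 oxygen is α and axial with C11 equatorial, and the C6 acetoxy group is β and axial, 1,3-diaxial to the C10 methyl and one C4 methyl. C13 is quaternary, two carbons away from the decalin, and cannot be relayed from the ring stereocentres. C9 and C10 are adjacent fully substituted carbons, so the C9–C10 bond is the most hindered bond of the skeleton. The cyclic enol ether C14=C15–O is acid-labile (hydration, or aromatization to a furan with loss of the C13–O9 bond), and the hindered acetate does not survive hydride or strong base; the enol ether must therefore be made late under basic conditions and the acetate last. The strategy rests on one feature: C4 (gem-dimethyl), C10 (angular methyl) and C9 (oxygenated spiro carbon) are the 1,5,9-carbons of a head-to-tail polyene cyclization (bonds C4–C5 and C9–C10). The terminating alkene carbon C9 may already carry the ring oxygen if it is the β-carbon of a 3(2H)-furanone built from O, C9, C11, C12 and C13.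

## Retrosynthetic reasoning

**C6 acetate (37 ⇐ 36 ⇐ 35).** The acetate is removed first because it is the least robust group. The axial 6β-alcohol 36 is traced to ketone 35: hydride attack on a C6 ketone comes from the α face, opposite the two axial methyl groups, and gives the axial alcohol. This also allows C6 to carry an equatorial (α) oxygen earlier, where the cyclization needs it.

**Dihydrofuran (35 ⇐ 33 ⇐ 31 ⇐ 30).** The enol ether is cut at C15–O16 and C14=C15 to lactol 33, i.e. a C16 alcohol and a C15 aldehyde on C13. The two arms are kept apart as a benzyl ether (C16) and a silyl ether (C15) so that C15 can be oxidized first. Since the C6 and C15 silyl ethers fall together, diol 30 is oxidized at both positions in one operation to keto aldehyde 31.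

**C12 methylene (30 ⇐ 29 ⇐ 28 ⇐ 26 ⇐ 25).** The C12 carbonyl of 25 is what makes C9 a radical acceptor; it has no place in 37 and is removed by reduction and radical deoxygenation. A radical method is chosen because basic or hydrazone-based methods risk β-elimination of the C9 or C13 ether oxygen.

**Rings A and B (25 ⇐ 24).** C4–C5 and C9–C10 are cut together. This is the only disconnection that removes both carbocycles, the C9/C10 vicinal fully substituted pair and three stereocentres (C5, C9, C10) at once, and it leaves an acyclic chain whose stereocentres (C6, C8, C13) can be made independently. The forward reaction is a hydrogen-atom-transfer-initiated radical bicyclization of dienyl furanone 24. It must start at the terminal alkene, close 6-endo then 6-exo, and fold so that the C6 and C8 substituents are equatorial. A radical rather than a cationic process is required because the allylic C6 silyl ether of 24 would ionize under acid.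

**Furanone (24 ⇐ 22).** The O–C9 bond is cut to give α'-hydroxy ynone 22. Its amine-mediated cycloisomerization is regiochemically unambiguous (oxygen to the alkyne carbon remote from the ketone) and needs neither acid nor metal, which the allylic silyl ether and the 1,6-enyne would not tolerate well.

**C11–C12 (22 ⇐ 11 + 19).** Cutting next to the carbonyl gives terminal alkyne 11 (C1–C11 with C6 and C8) and N-methoxy-N-methylamide 19 (C12–C16 with C13). This is the convergent point. An acetylide acylation gives the ynone oxidation level directly, and no stereocentre is formed.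

**Alkyne 11 (11 ⇐ 10 ⇐ 9 ⇐ 8 ⇐ 7).** The alkyne carbon C11 is added to aldehyde 10, which comes from ester 9. The C6 carbinol of 8 is traced to enone 7 so that it can be set by a catalyst-controlled reduction, independent of the remote C8 centre.

**C6–C7 (7 ⇐ 5 + 3; 5 ⇐ 4; 3 ⇐ 2 ⇐ 1).** Enone 7 is cut between the carbonyl and C7 into acyl chloride 3 (C1–C6, C10 with both alkenes, from geranial 1 via acid 2) and the iodide 5 made from hydroxy ester 4. The ester-bearing alkylzinc from 5 acylates cleanly, keeps C8 intact, and its ester group is the later alkyne carbon C9, so no protecting group is spent on this fragment.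

**Quaternary C13 (19 ⇐ 18 ⇐ 17 ⇐ 15 ⇐ 13 ⇐ 12).** C13 bears O, C12, C14 and C16. In (S)-malic acid 12 the carbinol carbon already bears O, a carboxyl (C12) and the CH2CO2H arm (C14–C15) in the right sense. Only C16 is missing, and it is added by alkylation of the dioxolanone 13 with retention (self-regeneration of the stereocentre). Reduction of the side-chain acid, lactonization to 17 and opening to the amide give 19 with each carbon at the oxidation level needed later.

## Alternatives that were turned down

**Alternative 1:** Ring A is cut at C1–C10 and C4–C5 and traced to a [4+2] addition between 2,6-dimethyl-1,4-benzoquinone A2 (the future ring B) and the 2-silyloxy diene A3.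
- Forward key step: a chiral cationic oxazaborolidine Lewis acid directs A3 to one methyl-bearing double bond of A2 and gives the cis-fused ene-dione A1, with the C10 quaternary centre set by the catalyst.
- For it: the absolute configuration comes from a catalyst; ring B arrives with oxygen at C6 and C9 and the methyl group at C8; enantioselective quinone cycloadditions of this type are established. On precedent for the key step this route is stronger than the chosen one.
- Against it for 37: A3 carries two methyl groups on the terminus that must bond to C5, which disfavours the s-cis conformer and slows bond formation next to the future gem-dimethyl carbon. A1 is cis-fused and must be epimerized at C5. The C2 oxygen must be removed in steps that build nothing. Most seriously, the C11–C16 chain must then be added to the C9 carbonyl, where attack anti to the axial C10 methyl would put carbon axial and oxygen equatorial, the opposite of 37. C8 and C13 remain open.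
- Comparison: the chosen route forms C9 with oxygen axial in the ring closure itself, brings C11–C16 in with the furanone, and puts no superfluous oxygen into ring A. It is shorter after the key step.

**Alternative 2:** The tetrahydrofuran is cut at C12–C13; the precursor is the iodide A5, a complete decalin whose tertiary C9 oxygen is etherified with a tetronate.
- Forward key step: Bu3SnH and azobis(isobutyronitrile) generate the primary C12 radical, which adds 5-exo-trig to the oxygen-bearing carbon C13 of the tetronate and gives spiro lactone A4.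
- For it: 5-exo addition of a primary radical to a β-alkoxy acrylate-type acceptor is well precedented and forms no bond between two fully substituted carbons. The ring closure itself is more certain than the chosen key step, and A4 already carries every carbon and the acetate.
- Against it for 37: all the difficult work moves in front of the key step. A5 needs the finished decalin with five stereocentres, and the hindered tertiary C9 hydroxyl next to quaternary C10 must be joined to the tetronate carbon, a slow addition–elimination. C13 would be formed under the influence of the distant decalin only, so its configuration is uncertain. A4 must be reduced to the lactol in the presence of the acetate.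
- Comparison: the chosen route takes C13 from the chiral pool, forms the C9–O bond while C9 is still an unhindered sp2 carbon, and builds the decalin rather than presupposing it.

**Alternative 3:** O–C13 and C9–C10 are cut; the precursor is keto epoxide A7, a 2,6,6-trimethylcyclohexene carrying the C6–C13 chain.
- Forward key step: BF3·OEt2 lets the C9 ketone oxygen open the 2,2-disubstituted epoxide at C13 with inversion. C10 of the tetrasubstituted ring A alkene then attacks the five-membered oxocarbenium ion at C9 (Prins closure of ring B), and loss of a C6 proton gives the 5-ene A6.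
- For it: the C9–C10 bond is made by a polar reaction between a planar oxocarbenium ion and a nucleophilic tetrasubstituted alkene, arguably more tolerant of crowding than radical addition. A7 is short to make, and C13 comes from an epoxide.
- Against it for 37: the 2,2-disubstituted epoxide can rearrange to an aldehyde (Meinwald rearrangement) before the ketone takes part. The tertiary C5 cation lies between two quaternary carbons and invites 1,2-methyl shifts. The C9/C10 facial selectivity rests on the C8 methyl alone. A6 still lacks the C6 oxygen and the C5 hydrogen (hydroboration, then the same oxidation–reduction inversion), and its free hydroxymethyl arm is only C14, so C15 has to be added.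
- Comparison: the chosen cyclization gives the C6 oxygen, H-5 and all sixteen side-chain and ring carbons in the product of the key step.

Key step: step 16

Remarks on the chemistry:
- Positions are numbered as in labdane in all explanations, so that atoms can be followed from the chain into the rings.
- Compound 1 is used as the pure 2E isomer.
- C12 in 26–28 and C15 in 33 and 34 are carried as epimer mixtures, because both centres disappear later.

## Route

Step 1
Reactants: 1 geranial, (2E)-3,7-dimethylocta-2,6-dienal
Product: 2 (2E)-3,7-dimethylocta-2,6-dienoic acid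
Conditions: NaClO2, NaH2PO4, 2-methylbut-2-ene, t-BuOH/H2O, 0 °C → rt
Reagents that add atoms: sodium chlorite, [Na+].[O-]Cl=O
Why: Pinnick oxidation converts the enal into the acid; the alkene scavenger removes hypochlorous acid so the two trisubstituted alkenes survive, and the 2E geometry is kept.

Step 2
Reactants: 2 (2E)-3,7-dimethylocta-2,6-dienoic acid
Product: 3 (2E)-3,7-dimethylocta-2,6-dienoyl chloride
Conditions: 1-chloro-N,N,2-trimethylprop-1-en-1-amine, CH2Cl2, 0 °C → rt; concentrated and used directly
Reagents that add atoms: 1-chloro-N,N,2-trimethylprop-1-en-1-amine, CC(C)=C(Cl)N(C)C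
Why: The α-chloroenamine forms the acyl chloride under neutral conditions, so no hydrogen chloride is present to add to the alkenes or to isomerize the 2,3-double bond.

Step 3
Reactants: 4 methyl (2R)-3-hydroxy-2-methylpropanoate
Product: 5 methyl (2S)-3-iodo-2-methylpropanoate
Conditions: I2, PPh3, imidazole, CH2Cl2, 0 °C → rt
Reagents that add atoms: iodine, II
Why: Appel-type iodination of the primary alcohol (phosphonium activation, SN2 by iodide); the stereocentre (later C8) is not touched, only its descriptor changes.

Step 4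
Reactants: 5 methyl (2S)-3-iodo-2-methylpropanoate; 3 (2E)-3,7-dimethylocta-2,6-dienoyl chloride
Product: 7 methyl (2R,5E)-2,6,10-trimethyl-4-oxoundeca-5,9-dienoate, via alkylzinc iodide 6 (not isolated)
Conditions: Zn dust (activated with BrCH2CH2Br and Me3SiCl), THF, 35 °C; then 3, Pd(PPh3)4 (5 mol%), THF, 0 °C → rt
Reagents that add atoms: none
Why: Zinc inserts into the primary C–I bond to give the ester-stabilized, configurationally stable reagent 6; Negishi acylation catalysed by zerovalent palladium forms C6–C7 and stops at the ketone, the β,β-disubstituted enone being inert to conjugate addition of the zinc reagent.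

Step 5
Reactants: 7 methyl (2R,5E)-2,6,10-trimethyl-4-oxoundeca-5,9-dienoate
Product: 8 methyl (2R,4S,5E)-4-hydroxy-2,6,10-trimethylundeca-5,9-dienoate
Conditions: (R)-1-methyl-3,3-diphenyltetrahydro-1H,3H-pyrrolo[1,2-c][1,3,2]oxazaborole (20 mol%), catecholborane, toluene, −78 °C; MeOH quench, neutral work-up
Reagents that add atoms: none
Why: Corey–Bakshi–Shibata reduction: the alkenyl group acts as the large and the methylene as the small ketone substituent, so the (R)-catalyst should deliver hydride to give the 4S carbinol (C6) by 1,2-reduction under catalyst control; the ester is not reduced at this temperature.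

Step 6
Reactants: 8 methyl (2R,4S,5E)-4-hydroxy-2,6,10-trimethylundeca-5,9-dienoate
Product: 9 methyl (2R,4S,5E)-4-[(tert-butyldimethylsilyl)oxy]-2,6,10-trimethylundeca-5,9-dienoate
Conditions: t-BuMe2SiOTf, 2,6-lutidine, CH2Cl2, −78 °C (on freshly prepared 8)
Reagents that add atoms: tert-butyldimethylsilyl trifluoromethanesulfonate, CC(C)(C)[Si](C)(C)OS(=O)(=O)C(F)(F)F
Why: Silylation with the silyl triflate at low temperature should outrun lactonization of the γ-hydroxy ester and installs the C6 silyl ether that later controls the folding.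

Step 7
Reactants: 9 methyl (2R,4S,5E)-4-[(tert-butyldimethylsilyl)oxy]-2,6,10-trimethylundeca-5,9-dienoate
Product: 10 (2R,4S,5E)-4-[(tert-butyldimethylsilyl)oxy]-2,6,10-trimethylundeca-5,9-dienal
Conditions: i-Bu2AlH (1.1 equiv), CH2Cl2, −78 °C; aq. potassium sodium tartrate
Reagents that add atoms: none
Why: Partial reduction of the methyl ester at −78 °C stops at the aldehyde oxidation level, and the non-basic conditions leave the α-stereocentre (C8) intact.

Step 8
Reactants: 10 (2R,4S,5E)-4-[(tert-butyldimethylsilyl)oxy]-2,6,10-trimethylundeca-5,9-dienal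
Product: 11 tert-butyldimethyl{[(3R,5S,6E)-3,7,11-trimethyldodeca-6,10-dien-1-yn-5-yl]oxy}silane
Conditions: dimethyl (1-diazo-2-oxopropyl)phosphonate, K2CO3, MeOH, 0 °C → rt
Reagents that add atoms: dimethyl (1-diazo-2-oxopropyl)phosphonate, COP(=O)(OC)C(=[N+]=[N-])C(C)=O
Why: Ohira–Bestmann homologation (Seyferth–Gilbert type) turns the aldehyde into the terminal alkyne C9≡C11 under mild carbonate conditions that are routinely used with α-methyl aldehydes without epimerization.

Step 9
Reactants: 12 (2S)-2-hydroxybutanedioic acid, (S)-malic acid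
Product: 13 2-[(2S,4S)-2-tert-butyl-5-oxo-1,3-dioxolan-4-yl]acetic acid
Conditions: t-BuCHO, TsOH·H2O (cat.), H2SO4 (cat.), pentane, reflux with water separator; recrystallization
Reagents that add atoms: 2,2-dimethylpropanal, CC(C)(C)C=O
Why: Acid-catalysed acetalization of the α-hydroxy acid unit gives the five-membered dioxolanone, the cis isomer being favoured and purified by crystallization; the acetal carbon stores the chirality of the future C13.

Step 10
Reactants: 13 2-[(2S,4S)-2-tert-butyl-5-oxo-1,3-dioxolan-4-yl]acetic acid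
Product: 15 2-[(2S,4R)-4-[(benzyloxy)methyl]-2-tert-butyl-5-oxo-1,3-dioxolan-4-yl]acetic acid, via dilithium enolate carboxylate 14 (not isolated)
Conditions: LiN(SiMe3)2 (2.2 equiv), THF, −78 °C; BnOCH2Cl (1.1 equiv), −78 → −30 °C; cold dilute HCl work-up
Reagents that add atoms: benzyl chloromethyl ether, ClCOCc1ccccc1
Why: Self-regeneration of the stereocentre: enolate 14 is alkylated anti to the tert-butyl group, so the benzyloxymethyl group (C16) replaces hydrogen with retention and the quaternary centre C13 is set; at −78 °C the enolate carbon should react faster than the lithium carboxylate.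

Step 11
Reactants: 15 2-[(2S,4R)-4-[(benzyloxy)methyl]-2-tert-butyl-5-oxo-1,3-dioxolan-4-yl]acetic acid
Product: 17 (3R)-3-[(benzyloxy)methyl]-3-hydroxyoxolan-2-one, via hydroxyethyl dioxolanone 16 (not isolated)
Conditions: BH3·SMe2, THF, 0 °C → rt; MeOH; then TsOH·H2O (cat.), CH2Cl2, rt
Reagents that add atoms: none
Why: Borane reduces the free carboxylic acid much faster than the dioxolanone carbonyl; under acid the primary alcohol of 16 transacylates onto that carbonyl to give the γ-lactone and releases the aldehyde auxiliary.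

Step 12
Reactants: 17 (3R)-3-[(benzyloxy)methyl]-3-hydroxyoxolan-2-one
Product: 18 (2R)-2-[(benzyloxy)methyl]-2,4-dihydroxy-N-methoxy-N-methylbutanamide
Conditions: MeNH(OMe)·HCl, AlMe3 (3 equiv each), CH2Cl2, 0 °C → rt; aq. potassium sodium tartrate
Reagents that add atoms: N,O-dimethylhydroxylamine hydrochloride, CNOC.Cl
Why: Aminolysis of the lactone by the aluminium amide (Weinreb amide formation) opens the ring; the tertiary hydroxyl is only deprotonated and returns on work-up.

Step 13
Reactants: 18 (2R)-2-[(benzyloxy)methyl]-2,4-dihydroxy-N-methoxy-N-methylbutanamide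
Product: 19 (2R)-2-[(benzyloxy)methyl]-4-[(tert-butyldiphenylsilyl)oxy]-2-hydroxy-N-methoxy-N-methylbutanamide
Conditions: t-BuPh2SiCl (1.05 equiv), imidazole, CH2Cl2, 0 °C (directly on crude 18)
Reagents that add atoms: tert-butylchlorodiphenylsilane, CC(C)(C)[Si](Cl)(c1ccccc1)c1ccccc1
Why: The primary hydroxyl is silylated selectively over the hindered tertiary one, which also blocks relactonization of the γ-hydroxy amide.

Step 14
Reactants: 11 tert-butyldimethyl{[(3R,5S,6E)-3,7,11-trimethyldodeca-6,10-dien-1-yn-5-yl]oxy}silane; 19 (2R)-2-[(benzyloxy)methyl]-4-[(tert-butyldiphenylsilyl)oxy]-2-hydroxy-N-methoxy-N-methylbutanamide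
Product: 22 (3R,7R,9S,10E)-3-[(benzyloxy)methyl]-9-[(tert-butyldimethylsilyl)oxy]-1-[(tert-butyldiphenylsilyl)oxy]-3-hydroxy-7,11,15-trimethylhexadeca-10,14-dien-5-yn-4-one, via lithium acetylide 20 (not isolated), via chloromagnesium alkoxide 21 (not isolated)
Conditions: 11 (1.0 equiv), n-BuLi, THF, −78 °C; separately 19 (1.2 equiv), i-PrMgCl (1.2 equiv), THF, −40 °C; combine, −78 → 0 °C; aq. NH4Cl
Reagents that add atoms: none
Why: Weinreb ketone synthesis: acetylide 20 adds once to the N-methoxy-N-methylamide and forms C11–C12; converting the tertiary hydroxyl into alkoxide 21 beforehand keeps it from quenching the acetylide, and the ynone is released only on work-up.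

Step 15
Reactants: 22 (3R,7R,9S,10E)-3-[(benzyloxy)methyl]-9-[(tert-butyldimethylsilyl)oxy]-1-[(tert-butyldiphenylsilyl)oxy]-3-hydroxy-7,11,15-trimethylhexadeca-10,14-dien-5-yn-4-one
Product: 24 (2R)-2-[(benzyloxy)methyl]-5-[(2R,4S,5E)-4-[(tert-butyldimethylsilyl)oxy]-6,10-dimethylundeca-5,9-dien-2-yl]-2-{2-[(tert-butyldiphenylsilyl)oxy]ethyl}furan-3(2H)-one, via diethylamino enone 23 (not isolated)
Conditions: Et2NH, EtOH, 0 °C → rt; then AcOH, THF/H2O, rt
Reagents that add atoms: none
Why: Conjugate addition of the secondary amine to the ynone gives enaminone 23; under mild acid the tertiary hydroxyl attacks its iminium form at C9 (5-exo-trig) and diethylamine is expelled, the known amine-mediated route from α'-hydroxy ynones to 3(2H)-furanones, which needs neither strong acid nor a metal.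

Step 16
Reactants: 24 (2R)-2-[(benzyloxy)methyl]-5-[(2R,4S,5E)-4-[(tert-butyldimethylsilyl)oxy]-6,10-dimethylundeca-5,9-dien-2-yl]-2-{2-[(tert-butyldiphenylsilyl)oxy]ethyl}furan-3(2H)-one
Product: 25 (5S,6S,8R,9R,10S,13R)-16-(benzyloxy)-6-[(tert-butyldimethylsilyl)oxy]-15-[(tert-butyldiphenylsilyl)oxy]-9,13-epoxylabdan-12-one
Conditions: Fe(acac)3 (1.0 equiv), PhSiH3 (2.5 equiv, slow addition), EtOH/HOCH2CH2OH (5:1), 0.01 M, degassed, 60 °C
Reagents that add atoms: none
Why: Proposed new method: an iron hydride formed from Fe(acac)3 and PhSiH3 in ethanol transfers a hydrogen atom to C3 of the terminal trisubstituted alkene of 24, the most electron-rich and least shielded alkene (C5=C10 carries the electron-withdrawing, bulky allylic silyloxy group and C9=C11 is electron-poor), giving the tertiary C4 radical. Ring A closes by 6-endo-trig attack of C4 on C5, and ring B closes by 6-exo-trig addition of the tertiary C10 radical to C9, the oxygen-bearing β-carbon of the vinylogous ester; the C11 α-keto radical is then reduced by divalent iron and the enolate protonated by the solvent. The closest known reaction type is the iron-hydride-initiated reductive radical bicyclization of 1,5-dienes that ends on an enone or acrylate; new here is an end carbon that is fully substituted and carries the ring oxygen, so that C9–C10 joins two fully substituted carbons and a spiro ether results. C5 and C10 follow from the E alkene reacting through a chair–chair transition state with anti addition across C5=C10, which gives the trans ring fusion. The sense of folding is set by the existing centres: only one chair of the nascent ring B has both the C6 silyloxy group and the C8 methyl group equatorial, and the other alkene face would force both axial. C9 is set by the orientation of the planar furanone in that chair, the C9=C11 bond lying equatorial so that the small ring oxygen takes the axial position and C11 avoids the axial hydrogens at C5 and C7. The step needs site-selective initiation, 6-endo then 6-exo regiochemistry, trans fusion and C9 face selectivity, which rest on alkene electronics, on attack at the unsubstituted C5 terminus and then at the conjugate position of the furanone, on the E geometry, and on the two equatorial substituents; high dilution and slow silane addition are meant to keep reduction of the C10 radical slower than ring closure.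

Step 17
Reactants: 25 (5S,6S,8R,9R,10S,13R)-16-(benzyloxy)-6-[(tert-butyldimethylsilyl)oxy]-15-[(tert-butyldiphenylsilyl)oxy]-9,13-epoxylabdan-12-one
Product: 26 (5S,6S,8R,9R,10S,13R)-16-(benzyloxy)-6-[(tert-butyldimethylsilyl)oxy]-15-[(tert-butyldiphenylsilyl)oxy]-9,13-epoxylabdan-12-ol (C12 epimers)
Conditions: NaBH4, MeOH/THF, 0 °C
Reagents that add atoms: none
Why: Borohydride reduction of the five-ring ketone; the configuration of the new carbinol does not matter because C12 is deoxygenated.

Step 18
Reactants: 26 (5S,6S,8R,9R,10S,13R)-16-(benzyloxy)-6-[(tert-butyldimethylsilyl)oxy]-15-[(tert-butyldiphenylsilyl)oxy]-9,13-epoxylabdan-12-ol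
Product: 28 O-[(5S,6S,8R,9R,10S,13R)-16-(benzyloxy)-6-[(tert-butyldimethylsilyl)oxy]-15-[(tert-butyldiphenylsilyl)oxy]-9,13-epoxylabdan-12-yl] S-methyl carbonodithioate, via sodium xanthate 27 (not isolated)
Conditions: NaH, imidazole (cat.), THF, 0 °C → rt; CS2; then MeI
Reagents that add atoms: carbon disulfide, S=C=S; iodomethane, CI
Why: Xanthate formation: the alkoxide adds to carbon disulfide and salt 27 is S-methylated; the method is reliable for hindered secondary alcohols.

Step 19
Reactants: 28 O-[(5S,6S,8R,9R,10S,13R)-16-(benzyloxy)-6-[(tert-butyldimethylsilyl)oxy]-15-[(tert-butyldiphenylsilyl)oxy]-9,13-epoxylabdan-12-yl] S-methyl carbonodithioate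
Product: 29 (5S,6S,8R,9R,10S,13R)-16-(benzyloxy)-6-[(tert-butyldimethylsilyl)oxy]-15-[(tert-butyldiphenylsilyl)oxy]-9,13-epoxylabdane
Conditions: Bu3SnH, azobis(isobutyronitrile) (cat.), toluene, 110 °C
Reagents that add atoms: none
Why: Barton–McCombie deoxygenation: the stannyl radical adds to the thiocarbonyl, the C12–O bond fragments and the secondary C12 radical takes hydrogen from the stannane; the neighbouring C–O bonds at C13 do not fragment because alkoxy radicals are poor leaving groups.

Step 20
Reactants: 29 (5S,6S,8R,9R,10S,13R)-16-(benzyloxy)-6-[(tert-butyldimethylsilyl)oxy]-15-[(tert-butyldiphenylsilyl)oxy]-9,13-epoxylabdane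
Product: 30 (5S,6S,8R,9R,10S,13R)-16-(benzyloxy)-9,13-epoxylabdane-6,15-diol
Conditions: Bu4NF (excess), THF, 50 °C
Reagents that add atoms: none
Why: Fluoride cleaves both silyl ethers in one operation and frees the C6 and C15 hydroxyls, while the benzyl ether at C16 stays.

Step 21
Reactants: 30 (5S,6S,8R,9R,10S,13R)-16-(benzyloxy)-9,13-epoxylabdane-6,15-diol
Product: 31 (5S,8R,9R,10S,13R)-16-(benzyloxy)-6-oxo-9,13-epoxylabdan-15-al
Conditions: Dess–Martin periodinane (3 equiv), NaHCO3, CH2Cl2, rt
Reagents that add atoms: none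
Why: Dess–Martin oxidation of both alcohols under buffered, non-basic conditions gives the C6 ketone and the C15 aldehyde without β-elimination of the C13 ether oxygen.

Step 22
Reactants: 31 (5S,8R,9R,10S,13R)-16-(benzyloxy)-6-oxo-9,13-epoxylabdan-15-al
Product: 33 (5S,8R,9R,10S,13R)-15-hydroxy-9,13:15,16-diepoxylabdan-6-one (C15 epimers), via hydroxy aldehyde 32 (not isolated)
Conditions: H2 (1 atm), 10% Pd/C, EtOAc, rt
Reagents that add atoms: none
Why: Hydrogenolysis of the benzyl ether frees the C16 hydroxyl of 32, which adds to the C15 aldehyde to form the five-membered lactol; neither the ketone nor the aliphatic aldehyde is reduced under these conditions.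

Step 23
Reactants: 33 (5S,8R,9R,10S,13R)-15-hydroxy-9,13:15,16-diepoxylabdan-6-one
Product: 35 (5S,8R,9R,10S,13R)-9,13:15,16-diepoxylabd-14-en-6-one, via lactol mesylate 34 (not isolated)
Conditions: MeSO2Cl, Et3N (excess), CH2Cl2, −20 → 40 °C
Reagents that add atoms: none
Why: Sulfonylation of the lactol hydroxyl gives 34, and amine-induced elimination toward C14, the only carbon with β-hydrogens, gives the cyclic enol ether; the medium stays basic, so the acid-labile spiro ether is not ionized.

Step 24
Reactants: 35 (5S,8R,9R,10S,13R)-9,13:15,16-diepoxylabd-14-en-6-one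
Product: 36 (5S,6R,8R,9R,10S,13R)-9,13:15,16-diepoxylabd-14-en-6-ol
Conditions: LiBH(s-Bu)3, THF, −78 °C; then NaOH, H2O2, 0 °C
Reagents that add atoms: none
Why: The bulky hydride attacks the C6 ketone from the α face, opposite the axial methyl groups at C10 and C4, and gives the axial 6β-alcohol; the enol ether is inert to hydride and to alkaline peroxide.

Step 25
Reactants: 36 (5S,6R,8R,9R,10S,13R)-9,13:15,16-diepoxylabd-14-en-6-ol
Product: 37 (5S,6R,8R,9R,10S,13R)-9,13:15,16-diepoxylabd-14-en-6-yl acetate (target)
Conditions: Ac2O, 4-(dimethylamino)pyridine, Et3N, CH2Cl2, rt → 40 °C; NaHCO3 work-up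
Reagents that add atoms: acetic anhydride, CC(=O)OC(C)=O
Why: Nucleophile-catalysed acylation of the hindered axial alcohol under basic conditions that the enol ether and the spiro ether tolerate.

## Compound list

1 | geranial, (2E)-3,7-dimethylocta-2,6-dienal | CC(C)=CCC/C(C)=C/C=O | starting material
2 | (2E)-3,7-dimethylocta-2,6-dienoic acid | CC(C)=CCC/C(C)=C/C(=O)O | intermediate
3 | (2E)-3,7-dimethylocta-2,6-dienoyl chloride | CC(C)=CCC/C(C)=C/C(Cl)=O | intermediate
4 | methyl (2R)-3-hydroxy-2-methylpropanoate | OC[C@@H](C)C(=O)OC | starting material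
5 | methyl (2S)-3-iodo-2-methylpropanoate | IC[C@@H](C)C(=O)OC | intermediate
6 | [(2S)-3-methoxy-2-methyl-3-oxopropyl]zinc iodide (formed in situ) | I[Zn]C[C@@H](C)C(=O)OC | intermediate
7 | methyl (2R,5E)-2,6,10-trimethyl-4-oxoundeca-5,9-dienoate | CC(C)=CCC/C(C)=C/C(=O)C[C@@H](C)C(=O)OC | intermediate
8 | methyl (2R,4S,5E)-4-hydroxy-2,6,10-trimethylundeca-5,9-dienoate | CC(C)=CCC/C(C)=C/[C@@H](O)C[C@@H](C)C(=O)OC | intermediate
9 | methyl (2R,4S,5E)-4-[(tert-butyldimethylsilyl)oxy]-2,6,10-trimethylundeca-5,9-dienoate | CC(C)=CCC/C(C)=C/[C@@H](O[Si](C)(C)C(C)(C)C)C[C@@H](C)C(=O)OC | intermediate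
10 | (2R,4S,5E)-4-[(tert-butyldimethylsilyl)oxy]-2,6,10-trimethylundeca-5,9-dienal | CC(C)=CCC/C(C)=C/[C@@H](O[Si](C)(C)C(C)(C)C)C[C@@H](C)C=O | intermediate
11 | tert-butyldimethyl{[(3R,5S,6E)-3,7,11-trimethyldodeca-6,10-dien-1-yn-5-yl]oxy}silane | CC(C)=CCC/C(C)=C/[C@@H](O[Si](C)(C)C(C)(C)C)C[C@@H](C)C#C | intermediate
12 | (2S)-2-hydroxybutanedioic acid, (S)-malic acid | OC(=O)C[C@H](O)C(=O)O | starting material
13 | 2-[(2S,4S)-2-tert-butyl-5-oxo-1,3-dioxolan-4-yl]acetic acid | OC(=O)C[C@@H]1O[C@H](C(C)(C)C)OC1=O | intermediate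
14 | dilithium 2-[(2S)-2-tert-butyl-5-oxido-1,3-dioxol-4-yl]acetate (formed in situ) | [Li+].[Li+].[O-]C(=O)CC1=C([O-])O[C@@H](C(C)(C)C)O1 | intermediate
15 | 2-[(2S,4R)-4-[(benzyloxy)methyl]-2-tert-butyl-5-oxo-1,3-dioxolan-4-yl]acetic acid | OC(=O)C[C@]1(COCc2ccccc2)O[C@H](C(C)(C)C)OC1=O | intermediate
16 | (2S,5R)-5-[(benzyloxy)methyl]-2-tert-butyl-5-(2-hydroxyethyl)-1,3-dioxolan-4-one (formed in situ) | OCC[C@]1(COCc2ccccc2)O[C@H](C(C)(C)C)OC1=O | intermediate
17 | (3R)-3-[(benzyloxy)methyl]-3-hydroxyoxolan-2-one | O=C1OCC[C@@]1(O)COCc1ccccc1 | intermediate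
18 | (2R)-2-[(benzyloxy)methyl]-2,4-dihydroxy-N-methoxy-N-methylbutanamide | CON(C)C(=O)[C@](O)(COCc1ccccc1)CCO | intermediate
19 | (2R)-2-[(benzyloxy)methyl]-4-[(tert-butyldiphenylsilyl)oxy]-2-hydroxy-N-methoxy-N-methylbutanamide | CON(C)C(=O)[C@](O)(COCc1ccccc1)CCO[Si](c1ccccc1)(c1ccccc1)C(C)(C)C | intermediate
20 | lithium acetylide of 11 (formed in situ) | CC(C)=CCC/C(C)=C/[C@@H](O[Si](C)(C)C(C)(C)C)C[C@@H](C)C#C[Li] | intermediate
21 | chloromagnesium alkoxide of 19 (formed in situ) | CON(C)C(=O)[C@](O[Mg]Cl)(COCc1ccccc1)CCO[Si](c1ccccc1)(c1ccccc1)C(C)(C)C | intermediate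
22 | (3R,7R,9S,10E)-3-[(benzyloxy)methyl]-9-[(tert-butyldimethylsilyl)oxy]-1-[(tert-butyldiphenylsilyl)oxy]-3-hydroxy-7,11,15-trimethylhexadeca-10,14-dien-5-yn-4-one | CC(C)=CCC/C(C)=C/[C@@H](O[Si](C)(C)C(C)(C)C)C[C@@H](C)C#CC(=O)[C@](O)(COCc1ccccc1)CCO[Si](c1ccccc1)(c1ccccc1)C(C)(C)C | intermediate
23 | (3R,7R,9S,10E)-3-[(benzyloxy)methyl]-9-[(tert-butyldimethylsilyl)oxy]-1-[(tert-butyldiphenylsilyl)oxy]-6-(diethylamino)-3-hydroxy-7,11,15-trimethylhexadeca-5,10,14-trien-4-one (formed in situ, enamine geometry not defined) | CC(C)=CCC/C(C)=C/[C@@H](O[Si](C)(C)C(C)(C)C)C[C@@H](C)C(N(CC)CC)=CC(=O)[C@](O)(COCc1ccccc1)CCO[Si](c1ccccc1)(c1ccccc1)C(C)(C)C | intermediate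
24 | (2R)-2-[(benzyloxy)methyl]-5-[(2R,4S,5E)-4-[(tert-butyldimethylsilyl)oxy]-6,10-dimethylundeca-5,9-dien-2-yl]-2-{2-[(tert-butyldiphenylsilyl)oxy]ethyl}furan-3(2H)-one | CC(C)=CCC/C(C)=C/[C@@H](O[Si](C)(C)C(C)(C)C)C[C@@H](C)C1=CC(=O)[C@](COCc2ccccc2)(CCO[Si](c2ccccc2)(c2ccccc2)C(C)(C)C)O1 | intermediate
25 | (5S,6S,8R,9R,10S,13R)-16-(benzyloxy)-6-[(tert-butyldimethylsilyl)oxy]-15-[(tert-butyldiphenylsilyl)oxy]-9,13-epoxylabdan-12-one | CC(C)(C)[Si](C)(C)O[C@H]1C[C@@H](C)[C@]2(CC(=O)[C@](COCc3ccccc3)(CCO[Si](c3ccccc3)(c3ccccc3)C(C)(C)C)O2)[C@@]2(C)CCCC(C)(C)[C@H]12 | intermediate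
26 | (5S,6S,8R,9R,10S,13R)-16-(benzyloxy)-6-[(tert-butyldimethylsilyl)oxy]-15-[(tert-butyldiphenylsilyl)oxy]-9,13-epoxylabdan-12-ol (C12 epimers) | CC(C)(C)[Si](C)(C)O[C@H]1C[C@@H](C)[C@]2(CC(O)[C@](COCc3ccccc3)(CCO[Si](c3ccccc3)(c3ccccc3)C(C)(C)C)O2)[C@@]2(C)CCCC(C)(C)[C@H]12 | intermediate
27 | sodium O-(labdan-12-yl) carbonodithioate derived from 26 (formed in situ) | [Na+].CC(C)(C)[Si](C)(C)O[C@H]1C[C@@H](C)[C@]2(CC(OC(=S)[S-])[C@](COCc3ccccc3)(CCO[Si](c3ccccc3)(c3ccccc3)C(C)(C)C)O2)[C@@]2(C)CCCC(C)(C)[C@H]12 | intermediate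
28 | O-[(5S,6S,8R,9R,10S,13R)-16-(benzyloxy)-6-[(tert-butyldimethylsilyl)oxy]-15-[(tert-butyldiphenylsilyl)oxy]-9,13-epoxylabdan-12-yl] S-methyl carbonodithioate | CC(C)(C)[Si](C)(C)O[C@H]1C[C@@H](C)[C@]2(CC(OC(=S)SC)[C@](COCc3ccccc3)(CCO[Si](c3ccccc3)(c3ccccc3)C(C)(C)C)O2)[C@@]2(C)CCCC(C)(C)[C@H]12 | intermediate
29 | (5S,6S,8R,9R,10S,13R)-16-(benzyloxy)-6-[(tert-butyldimethylsilyl)oxy]-15-[(tert-butyldiphenylsilyl)oxy]-9,13-epoxylabdane | CC(C)(C)[Si](C)(C)O[C@H]1C[C@@H](C)[C@]2(CC[C@](COCc3ccccc3)(CCO[Si](c3ccccc3)(c3ccccc3)C(C)(C)C)O2)[C@@]2(C)CCCC(C)(C)[C@H]12 | intermediate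
30 | (5S,6S,8R,9R,10S,13R)-16-(benzyloxy)-9,13-epoxylabdane-6,15-diol | O[C@H]1C[C@@H](C)[C@]2(CC[C@](COCc3ccccc3)(CCO)O2)[C@@]2(C)CCCC(C)(C)[C@H]12 | intermediate
31 | (5S,8R,9R,10S,13R)-16-(benzyloxy)-6-oxo-9,13-epoxylabdan-15-al | O=C1C[C@@H](C)[C@]2(CC[C@](COCc3ccccc3)(CC=O)O2)[C@@]2(C)CCCC(C)(C)[C@H]12 | intermediate
32 | (5S,8R,9R,10S,13R)-16-hydroxy-6-oxo-9,13-epoxylabdan-15-al (formed in situ) | O=C1C[C@@H](C)[C@]2(CC[C@](CO)(CC=O)O2)[C@@]2(C)CCCC(C)(C)[C@H]12 | intermediate
33 | (5S,8R,9R,10S,13R)-15-hydroxy-9,13:15,16-diepoxylabdan-6-one (C15 epimers) | O=C1C[C@@H](C)[C@]2(CC[C@]3(CC(O)OC3)O2)[C@@]2(C)CCCC(C)(C)[C@H]12 | intermediate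
34 | (5S,8R,9R,10S,13R)-6-oxo-9,13:15,16-diepoxylabdan-15-yl methanesulfonate (formed in situ) | O=C1C[C@@H](C)[C@]2(CC[C@]3(CC(OS(C)(=O)=O)OC3)O2)[C@@]2(C)CCCC(C)(C)[C@H]12 | intermediate
35 | (5S,8R,9R,10S,13R)-9,13:15,16-diepoxylabd-14-en-6-one | O=C1C[C@@H](C)[C@]2(CC[C@]3(C=COC3)O2)[C@@]2(C)CCCC(C)(C)[C@H]12 | intermediate
36 | (5S,6R,8R,9R,10S,13R)-9,13:15,16-diepoxylabd-14-en-6-ol | O[C@@H]1C[C@@H](C)[C@]2(CC[C@]3(C=COC3)O2)[C@@]2(C)CCCC(C)(C)[C@H]12 | intermediate
37 | (5S,6R,8R,9R,10S,13R)-9,13:15,16-diepoxylabd-14-en-6-yl acetate | CC(=O)O[C@@H]1C[C@@H](C)[C@]2(CC[C@]3(C=COC3)O2)[C@@]2(C)CCCC(C)(C)[C@H]12 | target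

## Step count and least certain steps

Total step count: 25. Longest linear sequence: 19 steps (steps 1, 2, 4–8 and 14–25, from 1).

**Step 16 (key step).** The second ring closure must join two fully substituted carbons, and the acceptor is a vinylogous ester, less electrophilic than a plain enone.
- Most likely failure: hydrogen-atom capture by the C10 radical before the 6-exo closure, which stops the cascade after ring A.
- Also possible: initiation at C5=C10 instead of C3=C4, and erosion of face selectivity at C9 if the furanone does not clearly prefer the equatorial orientation.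
- Fallback (known reaction types, from 22 back to 25): ynone 22 is semi-hydrogenated over Pd/CaCO3 poisoned with Pb(OAc)2 and quinoline to the (Z)-α'-hydroxy enone F1. Under Fe(acac)3/PhSiH3, F1 should undergo the established bicyclization that ends on a β-monosubstituted enone and give the bicyclic hydroxy ketone F2, which has hydrogen at C9. Dehydrogenation of F2 with 2-iodoxybenzoic acid (only C11 carries α-hydrogens) gives the exocyclic C9=C11 enone F3. Intramolecular oxa-Michael addition of the tertiary C13 hydroxyl to C9 (catalytic base, reversible, C11 expected to settle equatorial) closes the tetrahydrofuranone and returns to 25. The C–C bond forming cascade is thus separated from the C9–O bond formation.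

**Step 10.** Competing O-alkylation of the lithium carboxylate by the chloromethyl ether, and decomposition of the dioxolanone enolate above about −30 °C, would lower the conversion to the quaternary centre.
- Fallback (from 13 back to 19): acid 13 is reduced with BH3·SMe2 to the hydroxyethyl dioxolanone F4 and silylated at once with t-BuPh2SiCl to F5. The mono-enolate of F5 (LiN(i-Pr)2, −78 °C), which has no carboxylate, is alkylated with BnOCH2Cl anti to the tert-butyl group to give F6. Aminolysis of F6 with MeNH(OMe)·HCl/AlMe3 opens the dioxolanone and gives 19 directly, bypassing 15–18.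

**Step 14.** The amide carbonyl is flanked by a quaternary, alkoxide-bearing carbon; slow addition and proton transfer would return alkyne 11.
- Fallback (from 19 back to 22): 19 is reduced with LiAlH4 at −78 °C to the α-hydroxy aldehyde F7. Acetylide 20 adds to the far more electrophilic aldehyde to give the propargylic diol F8 as a C12 epimer mixture. MnO2 oxidizes the secondary propargylic alcohol selectively to 22.

**Step 6 (with step 5).** The γ-hydroxy ester 8 can lactonize with loss of methanol during work-up or before silylation, which withdraws the substrate of step 6.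
- Fallback (from 8 back to 11): lactonization of 8 is driven to completion (catalytic 1,8-diazabicyclo[5.4.0]undec-7-ene, toluene) to the lactone F9. i-Bu2AlH at −78 °C gives the lactol F10, the Ohira–Bestmann reagent with K2CO3 in MeOH converts it into the alkynol F11, and silylation gives 11.

**Step 23.** If acid builds up, ionization at C15 can be followed by opening of the neighbouring C13–O9 ether and aromatization to a furan; elimination may also stall at the sulfonate or chloride stage.
- Fallback (from 33 back to 35): lactol 33 is converted with N-(phenylselanyl)phthalimide and PBu3 into the selenoacetal F12. Oxidation with H2O2/NaHCO3 at 0 °C gives the selenoxide, which undergoes syn-elimination toward C14 under neutral conditions and returns 35.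

## Further compounds

F1 | step 16 | (3R,5Z,7R,9S,10E)-3-[(benzyloxy)methyl]-9-[(tert-butyldimethylsilyl)oxy]-1-[(tert-butyldiphenylsilyl)oxy]-3-hydroxy-7,11,15-trimethylhexadeca-5,10,14-trien-4-one | CC(C)=CCC/C(C)=C/[C@@H](O[Si](C)(C)C(C)(C)C)C[C@@H](C)/C=C\C(=O)[C@](O)(COCc1ccccc1)CCO[Si](c1ccccc1)(c1ccccc1)C(C)(C)C
F2 | step 16 | (5S,6S,8R,9S,10R,13R)-16-(benzyloxy)-6-[(tert-butyldimethylsilyl)oxy]-15-[(tert-butyldiphenylsilyl)oxy]-13-hydroxylabdan-12-one | CC(C)(C)[Si](C)(C)O[C@H]1C[C@@H](C)[C@H](CC(=O)[C@](O)(COCc2ccccc2)CCO[Si](c2ccccc2)(c2ccccc2)C(C)(C)C)[C@@]2(C)CCCC(C)(C)[C@H]12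
F3 | step 16 | (5S,6S,8R,10S,13R)-16-(benzyloxy)-6-[(tert-butyldimethylsilyl)oxy]-15-[(tert-butyldiphenylsilyl)oxy]-13-hydroxylabd-9(11)-en-12-one (alkene geometry not defined) | CC(C)(C)[Si](C)(C)O[C@H]1C[C@@H](C)C(=CC(=O)[C@](O)(COCc2ccccc2)CCO[Si](c2ccccc2)(c2ccccc2)C(C)(C)C)[C@@]2(C)CCCC(C)(C)[C@H]12
F4 | step 10 | (2S,5S)-2-tert-butyl-5-(2-hydroxyethyl)-1,3-dioxolan-4-one | OCC[C@@H]1O[C@H](C(C)(C)C)OC1=O
F5 | step 10 | (2S,5S)-2-tert-butyl-5-{2-[(tert-butyldiphenylsilyl)oxy]ethyl}-1,3-dioxolan-4-one | CC(C)(C)[Si](OCC[C@@H]1O[C@H](C(C)(C)C)OC1=O)(c1ccccc1)c1ccccc1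
F6 | step 10 | (2S,5R)-5-[(benzyloxy)methyl]-2-tert-butyl-5-{2-[(tert-butyldiphenylsilyl)oxy]ethyl}-1,3-dioxolan-4-one | CC(C)(C)[Si](OCC[C@]1(COCc2ccccc2)O[C@H](C(C)(C)C)OC1=O)(c1ccccc1)c1ccccc1
F7 | step 14 | (2R)-2-[(benzyloxy)methyl]-4-[(tert-butyldiphenylsilyl)oxy]-2-hydroxybutanal | O=C[C@](O)(COCc1ccccc1)CCO[Si](c1ccccc1)(c1ccccc1)C(C)(C)C
F8 | step 14 | (3R,7R,9S,10E)-3-[(benzyloxy)methyl]-9-[(tert-butyldimethylsilyl)oxy]-1-[(tert-butyldiphenylsilyl)oxy]-7,11,15-trimethylhexadeca-10,14-dien-5-yne-3,4-diol (C4 epimers) | CC(C)=CCC/C(C)=C/[C@@H](O[Si](C)(C)C(C)(C)C)C[C@@H](C)C#CC(O)[C@](O)(COCc1ccccc1)CCO[Si](c1ccccc1)(c1ccccc1)C(C)(C)C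
F9 | step 6 | (3R,5S)-5-[(1E)-2,6-dimethylhepta-1,5-dien-1-yl]-3-methyloxolan-2-one | CC(C)=CCC/C(C)=C/[C@@H]1C[C@@H](C)C(=O)O1
F10 | step 6 | (3R,5S)-5-[(1E)-2,6-dimethylhepta-1,5-dien-1-yl]-3-methyloxolan-2-ol (C2 epimers) | CC(C)=CCC/C(C)=C/[C@@H]1C[C@@H](C)C(O)O1
F11 | step 6 | (3R,5S,6E)-3,7,11-trimethyldodeca-6,10-dien-1-yn-5-ol | CC(C)=CCC/C(C)=C/[C@@H](O)C[C@@H](C)C#C
F12 | step 23 | (5S,8R,9R,10S,13R)-15-(phenylselanyl)-9,13:15,16-diepoxylabdan-6-one (C15 epimers) | O=C1C[C@@H](C)[C@]2(CC[C@]3(CC([Se]c4ccccc4)OC3)O2)[C@@]2(C)CCCC(C)(C)[C@H]12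
A1 | alternative 1 | cis-fused 2,5,5,8a-tetramethyl-7-[(triisopropylsilyl)oxy]-4a,5,8,8a-tetrahydronaphthalene-1,4-dione (configuration as in the SMILES) | O=C1C=C(C)C(=O)[C@@]2(C)CC(O[Si](C(C)C)(C(C)C)C(C)C)=CC(C)(C)[C@@H]12
A2 | alternative 1 | 2,6-dimethylcyclohexa-2,5-diene-1,4-dione | CC1=CC(=O)C=C(C)C1=O
A3 | alternative 1 | triisopropyl[(4-methylpenta-1,3-dien-2-yl)oxy]silane | C=C(O[Si](C(C)C)(C(C)C)C(C)C)C=C(C)C
A4 | alternative 2 | 6β-acetoxy-9α,13-epoxylabdan-16,15-olide | CC(=O)O[C@@H]1C[C@@H](C)[C@]2(CC[C@]3(CC(=O)OC3)O2)[C@@]2(C)CCCC(C)(C)[C@H]12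
A5 | alternative 2 | 6β-acetoxy-12-iodo-9α-[(5-oxo-2,5-dihydrofuran-3-yl)oxy]-13,14,15,16-tetranorlabdane | CC(=O)O[C@@H]1C[C@@H](C)[C@@](CCI)(OC2=CC(=O)OC2)[C@@]2(C)CCCC(C)(C)[C@H]12
A6 | alternative 3 | 16-[(tert-butyldiphenylsilyl)oxy]-9α,13-epoxy-15-norlabd-5-en-14-ol (configuration as in the SMILES) | C1C[C@@H](C)[C@]2(CC[C@](CO[Si](c3ccccc3)(c3ccccc3)C(C)(C)C)(CO)O2)[C@@]2(C)CCCC(C)(C)C=12
A7 | alternative 3 | 1-{2-[(tert-butyldiphenylsilyloxy)methyl]oxiran-2-yl}-4-methyl-6-(2,6,6-trimethylcyclohex-1-en-1-yl)hexan-3-one (configuration as in the SMILES) | CC1=C(CC[C@@H](C)C(=O)CC[C@@]2(CO[Si](c3ccccc3)(c3ccccc3)C(C)(C)C)CO2)C(C)(C)CCC1
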